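## Analysis of the target

The target is a (2S)-flavanone. Ring A (C4a to C8a) is fused to the dihydropyranone ring C (O1, C2, C3, C4), and C2 carries an unsubstituted phenyl ring B. Ring A bears a 3-methylbut-2-enyl (prenyl) group at C6 and, at C8, a methylene bridge to ring D, a C-methylated acetylphloroglucinol. C2 is the only stereocentre, so it has no partner to be related to and must be set in the absolute sense. It is benzylic, carries O1 and lies β to the C4 ketone, so base (retro-oxa-Michael opening to the chalcone) or a strong Lewis acid can racemise it. The sensitive groups are the prenyl group between C5–OH and C7–OH (acid closes it to a chroman), five free phenols, and the diarylmethane link between two electron-rich rings. The difficulty is ring A, a hexasubstituted phloroglucinol: its three oxygens have different roles (O1 in ring C, the chelated C5–OH, the C7–OH), C6 and C8 carry different carbon groups, and C4a carries the acyl carbon. Electrophilic substitution on a preformed phloroglucinol cannot tell C6 from C8 or one oxygen from another. The strategy therefore builds ring A from non-aromatic pieces so that the C8a oxygen, the C5 oxygen and the C7 oxygen appear as a silyl ether, an ethyl ether and a free phenol, C6 arrives prenylated, C8 arrives with the bridge carbon, and C4a is the only ring C–H.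

## Retrosynthetic reasoning

**26 back to 24.** The last operations only remove protecting groups. The ethyl ether on O5 of 25 is cut last because its selective removal depends on chelation between O5 and the C4 carbonyl, which exists only once ring C is closed. The four acetal (methoxymethyl) ethers of 24 are removed one step earlier under mild protic conditions that leave the ethyl ether in place.

**24 back to 22.** The C4–C4a bond is cut. C4a is the only unsubstituted carbon of ring A and is ortho, ortho and para to three oxygens, so an intramolecular acylation through mixed anhydride 23 can only go there and closes a six-membered ring. The C2 stereocentre is already in place and is not touched. This avoids a chalcone intermediate, which would give a racemic flavanone or demand an asymmetric cyclisation.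

**22 back to 19 and 20.** The O1–C2 bond is cut (through ester 21). A Mitsunobu etherification of phenol 19 with the purchasable (R)-hydroxy ester 20 forms this bond with inversion, so C2 is set as (S) by a stereospecific displacement. The forward step needs the C8a oxygen to be the only free phenol.

**19 back to 17.** Protecting-group changes only. The four phenols of 17 are capped as acetal ethers (18), then the silyl ether on the C8a oxygen is removed. The silyl ether is what distinguishes that oxygen from the others.

**17 back to 14 and 15.** The bond between the bridge carbon and ring D is cut. The bridge carbon stays on ring A as a CH2OMe group ortho to the free C7–OH of 14, which is a latent ortho-quinone methide (16). Ring D (15) has a single unsubstituted ring carbon, so the junction is unambiguous. The coupling is placed early so that the ionisable benzylic ether does not have to survive the later acidic steps, and while C4a is shielded by the neighbouring silyl ether.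

**14 back to 5 and 9.** This is the key disconnection. The bonds C7–C8, C4a–C8a and C6–C7 are cut, which takes ring A apart into cyclobutenone 5 (supplying C7, C4a, C5 with its ethoxy group, and C6 with its prenyl group) and siloxyalkyne 9 (supplying C8 with the CH2OMe group and C8a with its silyloxy group). What is gained is a ring A in which every position is already labelled. The forward reaction must give one regiochemistry in the ketene–alkyne union.

**5 and 9 back to starting materials.** 5 is cut across the four-membered ring into ethoxyacetylene 3 and ketene 4, which comes from acid chloride 2 and acid 1. 9 is cut at the O–Si bond and the C–O bond back to alkyne 6, through acetylide 7 and ynolate 8. Both precursors are reached in one or two steps by established chemistry.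

## Alternatives that were turned down

**Alternative 1:** The C4a–C4 bond and the C8a–O bond are cut together. Ring A is traced to an aryne across C4a–C8a, released from the silyl triflate A2, and the side chain to the chiral silyloxy acid A3.
- Forward key step: a fluoride source generates the aryne. The carboxylate of A3 adds through oxygen at C8a. The aryl anion then formed at C4a (placed there by the inductive effect of the C5 acetal ether) attacks the ester carbonyl just created, and acyl transfer gives the ortho-hydroxyaryl ketone A1. No ring is formed; ring C would be closed later by displacement of the carbinol with inversion.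
- For: it is convergent, makes the C4 carbonyl without acid, and the C5 oxygen controls the regiochemistry.
- Against:
  - A2 is a pentasubstituted benzene whose preparation meets the same problem of telling apart the positions of a prenylphloroglucinol.
  - Acyl transfer has to outrun protonation of a hindered aryl anion by the acid.
  - The fluoride threatens the silyl ether of A3 and invites β-elimination.
  - C8 of A1 is still unsubstituted, so the bridge to ring D remains to be made.
  - The later closure at a β-hydroxy ketone competes with dehydration to the chalcone, which would cost the stereocentre.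
- Comparison: this route is stronger on the C4a–C4 bond, since it needs no Friedel–Crafts step beside acetal ethers and a prenyl group. The chosen route offers instead a ring A (14) that already carries the bridge carbon at C8 and three distinguishable oxygens, made in one step from 5 and 9.

**Alternative 2:** The same C4–C4a disconnection that closes ring C in the chosen route, applied to a symmetric ring A. A bis-acetal of 2-prenylphloroglucinol is etherified to A5, in which the two carbons ortho to the ether oxygen are equivalent.
- Forward key step: one ortho carbon is joined to ring D, the ester is hydrolysed to the acid A6, and A6, activated as a mixed anhydride at low temperature, acylates the other ortho carbon (C4a) and closes ring C to give A4.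
- For: it is the shortest plan. O5 and O7 need not be told apart, and the final deprotection is mild acid only. On the endgame it is clearly stronger than the chosen route, because no ethyl ether has to be removed next to a prenyl group. The ring closure is the same reaction as step 10, so the two are equal there.
- Against:
  - A5 has no free phenol ortho to either position, so no quinone methide can be formed on ring A. The bridge must come from an electrophile on the ring D side in an intermolecular Friedel–Crafts alkylation, which can strike both equivalent positions (blocking C4a) and is reversible.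
  - Ring D would carry three free phenols into the mixed-anhydride step.
  - C-prenylation of phloroglucinol brings its own C/O and mono/di selectivity problems.
- Comparison: the chosen route spends more steps on protecting groups, but in 14 the carbons C8 and C4a differ from the moment ring A exists (CH2OMe against H), so the attachment of ring D is one defined event.

**Alternative 3:** The C2–C3 bond is cut. Ring C is traced to the diazoketone A8, an aryl diazomethyl ketone on C4a with a benzyl ether on the C8a oxygen.
- Forward key step: a chiral dirhodium tetracarboxylate catalyst turns A8 into a metal carbenoid at C3, which inserts into a benzylic C–H bond of the benzyl ether. This forms C2–C3, closes ring C and sets C2 under catalyst control to give A7.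
- For: the only stereocentre is made catalytically, and ring B and C2 come from a simple benzyl group. In principle this is stronger than the chosen route, which relies on a purchased enantiopure alcohol and a stoichiometric displacement.
- Against:
  - The ether oxygen lies in a 1,5 relationship to the carbenoid carbon, so oxonium ylide formation and a 1,2-benzyl shift to a 2-benzylbenzofuranone should be kinetically preferred over an insertion that needs a six-membered transition state.
  - Carbenoids carrying a single acceptor group are the least selective class in enantioselective C–H insertion.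
  - The prenyl alkene is a competing site (cyclopropanation).
  - The diazoketone has to be built on an acid flanked by two ortho substituents.
  - C8 of A7 is still unsubstituted and its two silyl ethers are alike, so the ring A problem is left open.
- Comparison: it may reach the flavanone core in fewer steps, but it stakes the stereocentre on an unfavourable competition. The chosen route sets C2 by a stereospecific SN2 reaction and places its risk in a ring-forming step with no stereochemical demand.

Key step: step 4

Assumption: 5 is used as the racemate because its only stereocentre becomes sp2 in step 4; 1, 3, 6, 15 and 20 are taken as purchasable.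

## Route

Step 1
Reactants: 1 5-methylhex-4-enoic acid
Product: 2 5-methylhex-4-enoyl chloride
Conditions: (COCl)2, DMF (cat.), CH2Cl2, 0 °C → rt
Reagents that add atoms: oxalyl chloride, ClC(=O)C(=O)Cl
Why: Acid chloride formation through the chloroiminium species from DMF and oxalyl chloride; the by-products are gases and the trisubstituted alkene should be inert under these conditions.

Step 2
Reactants: 2 5-methylhex-4-enoyl chloride; 3 ethoxyacetylene
Product: 5 rac-3-ethoxy-4-(3-methylbut-2-enyl)cyclobut-2-en-1-one, via prenylketene 4 (not isolated)
Conditions: Et3N, 3 (2.5 equiv), Et2O, 0 °C → rt, slow addition of 2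
Reagents that add atoms: none
Why: Dehydrochlorination gives aldoketene 4, which the electron-rich ynol ether traps in a ketene–alkoxyalkyne [2+2] cycloaddition; the nucleophilic terminal carbon of 3 bonds to the ketene carbonyl carbon, so the ethoxy group ends on C3 and the prenyl group on C4. Excess 3 and slow addition should suppress ketene dimerisation, and the alkene of 4 is too close to the ketene for an intramolecular cycloaddition.

Step 3
Reactants: 6 3-methoxyprop-1-yne
Product: 9 3-methoxy-1-(triisopropylsilyloxy)prop-1-yne, via lithium acetylide 7 (not isolated), via lithium ynolate 8 (not isolated)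
Conditions: n-BuLi, THF, −78 °C; LiOOt-Bu [t-BuOOH, LiN(SiMe3)2], −78 → 0 °C; TIPSOTf, −78 → 0 °C
Reagents that add atoms: tert-butyl hydroperoxide, CC(C)(C)OO; triisopropylsilyl trifluoromethanesulfonate, CC(C)[Si](C(C)C)(C(C)C)OS(=O)(=O)C(F)(F)F
Why: Electrophilic oxygenation of acetylide 7 by the lithium peroxide gives ynolate 8, and the bulky silyl triflate silylates it on oxygen; this is an established one-flask route to 1-siloxy-1-alkynes.

Step 4
Reactants: 5 rac-3-ethoxy-4-(3-methylbut-2-enyl)cyclobut-2-en-1-one; 9 3-methoxy-1-(triisopropylsilyloxy)prop-1-yne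
Product: 14 3-ethoxy-6-(methoxymethyl)-2-(3-methylbut-2-enyl)-5-(triisopropylsilyloxy)phenol, via vinylketene 10 (not isolated), via vinylcyclobutenone 11 (not isolated), via dienylketene 12 (not isolated), via cyclohexadienone 13 (not isolated)
Conditions: 9 (1.3 equiv), toluene, 110 °C, sealed tube
Reagents that add atoms: none
Why: Heating opens 5 by a reversible conrotatory 4π electrocyclic cleavage of its C1–C4 bond to vinylketene 10, which erases the stereocentre of 5. The carbonyl carbon of 10 is attacked by the alkyne carbon of 9 remote from oxygen, and the [2+2] cycloaddition closes to 11, forming C7–C8 and C4a–C8a. 11 reopens to dienylketene 12, and ring A closes by a thermally allowed disrotatory 6π electrocyclisation that forms C6–C7; tautomerisation of 13 gives the phenol. The closest known reaction type is the thermal benzannulation of cyclobutenones with siloxyalkynes to resorcinol monosilyl ethers (Danheiser benzannulation); here the 3-ethoxy group of 5 supplies the third oxygen. No stereocentre remains in 14, the sp3 centres of 11 and 13 being transient. The step needs one regiochemistry in the ketene–alkyne cycloaddition, and the polarisation of the ynol ether (nucleophilic at the carbon bearing CH2OMe) secures it, so that the silyloxy group ends on C8a and CH2OMe on C8 next to the free C7–OH. The ynol ether is far more nucleophilic than the prenyl alkene, and the two groups flanking the new phenol should shield it from acylation by 10. Because the ring openings are reversible, only the isomer of 12 with the dienyl arm turned towards the ketene needs to be populated for closure.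

Step 5
Reactants: 14 3-ethoxy-6-(methoxymethyl)-2-(3-methylbut-2-enyl)-5-(triisopropylsilyloxy)phenol; 15 1-(2,4,6-trihydroxy-3-methylphenyl)ethanone
Product: 17 1-[3-({4-ethoxy-2-hydroxy-3-(3-methylbut-2-enyl)-6-(triisopropylsilyloxy)phenyl}methyl)-2,4,6-trihydroxy-5-methylphenyl]ethanone, via quinone methide 16 (not isolated)
Conditions: 15 (2 equiv), camphorsulfonic acid (10 mol%), MeCN, 0 °C → rt
Reagents that add atoms: none
Why: Acid-promoted loss of the methoxy group from the benzylic ether ortho to the free C7–OH gives ortho-quinone methide 16 (or its protonated form), which the only unsubstituted ring carbon of 15 attacks in a Michael-type Friedel–Crafts alkylation that rearomatises both rings. C4a of 14 is flanked by the ethoxy group and the bulky silyl ether and 15 is in excess, which should disfavour self-condensation; catalytic acid at or below room temperature should leave the prenyl group and the aryl silyl ether intact.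

Step 6
Reactants: 17 1-[3-({4-ethoxy-2-hydroxy-3-(3-methylbut-2-enyl)-6-(triisopropylsilyloxy)phenyl}methyl)-2,4,6-trihydroxy-5-methylphenyl]ethanone
Product: 18 1-[3-({4-ethoxy-2-(methoxymethoxy)-3-(3-methylbut-2-enyl)-6-(triisopropylsilyloxy)phenyl}methyl)-2,4,6-tris(methoxymethoxy)-5-methylphenyl]ethanone
Conditions: NaH (4.4 equiv), MOMCl, DMF, 0 °C → rt
Reagents that add atoms: chloromethyl methyl ether, COCCl
Why: Williamson-type O-alkylation of the four phenoxides; the strong base is needed for the hydrogen-bonded phenol next to the acetyl group, and its amount is matched to the phenols so that the methyl ketone is not enolised.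

Step 7
Reactants: 18 1-[3-({4-ethoxy-2-(methoxymethoxy)-3-(3-methylbut-2-enyl)-6-(triisopropylsilyloxy)phenyl}methyl)-2,4,6-tris(methoxymethoxy)-5-methylphenyl]ethanone
Product: 19 1-[3-({4-ethoxy-6-hydroxy-2-(methoxymethoxy)-3-(3-methylbut-2-enyl)phenyl}methyl)-2,4,6-tris(methoxymethoxy)-5-methylphenyl]ethanone
Conditions: Bu4NF (1.2 equiv), AcOH (1.2 equiv), THF, 0 °C
Reagents that add atoms: none
Why: Fluoride cleaves the aryl silyl ether (driven by Si–F bond formation) and the acetic acid buffer keeps the medium non-basic, so the acetal ethers and the ketone stay untouched. This frees the C8a oxygen as the single phenol.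

Step 8
Reactants: 19 1-[3-({4-ethoxy-6-hydroxy-2-(methoxymethoxy)-3-(3-methylbut-2-enyl)phenyl}methyl)-2,4,6-tris(methoxymethoxy)-5-methylphenyl]ethanone; 20 ethyl (3R)-3-hydroxy-3-phenylpropanoate
Product: 21 ethyl (3S)-3-{2-[(3-acetyl-2,4,6-tris(methoxymethoxy)-5-methylphenyl)methyl]-5-ethoxy-3-(methoxymethoxy)-4-(3-methylbut-2-enyl)phenoxy}-3-phenylpropanoate
Conditions: PPh3, DIAD, 20 (1.5 equiv), toluene, 0 °C → rt
Reagents that add atoms: none
Why: Mitsunobu etherification: the secondary benzylic alcohol is activated on phosphorus and displaced by the phenoxide of 19 in an SN2 step with inversion, so the (R)-carbinol becomes the (S)-configured C2–O1 bond. 19 has a single acidic OH whose acidity lies in the range the reaction requires.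

Step 9
Reactants: 21 ethyl (3S)-3-{2-[(3-acetyl-2,4,6-tris(methoxymethoxy)-5-methylphenyl)methyl]-5-ethoxy-3-(methoxymethoxy)-4-(3-methylbut-2-enyl)phenoxy}-3-phenylpropanoate
Product: 22 (3S)-3-{2-[(3-acetyl-2,4,6-tris(methoxymethoxy)-5-methylphenyl)methyl]-5-ethoxy-3-(methoxymethoxy)-4-(3-methylbut-2-enyl)phenoxy}-3-phenylpropanoic acid
Conditions: LiOH·H2O, THF/MeOH/H2O, 0 °C; then cold dilute HCl to pH 4
Reagents that add atoms: lithium hydroxide, [Li+].[OH-]
Why: Saponification; at 0 °C hydroxide attack at the ester carbonyl should outpace α-deprotonation, and once the carboxylate has formed β-elimination of the aryloxide is disfavoured, so the aryl ether and the stereocentre persist.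

Step 10
Reactants: 22 (3S)-3-{2-[(3-acetyl-2,4,6-tris(methoxymethoxy)-5-methylphenyl)methyl]-5-ethoxy-3-(methoxymethoxy)-4-(3-methylbut-2-enyl)phenoxy}-3-phenylpropanoic acid
Product: 24 (2S)-8-{[3-acetyl-2,4,6-tris(methoxymethoxy)-5-methylphenyl]methyl}-5-ethoxy-7-(methoxymethoxy)-6-(3-methylbut-2-enyl)-2-phenyl-2,3-dihydro-4H-chromen-4-one, via mixed anhydride 23 (not isolated)
Conditions: (CF3CO)2O, CH2Cl2, −20 → 0 °C
Reagents that add atoms: none
Why: Intramolecular Friedel–Crafts acylation through mixed anhydride 23; C4a is the only unsubstituted carbon of ring A and is activated by three oxygens, so the six-membered ring C should close at low temperature without touching the stereocentre. Partial loss of acetal ethers to the acid released would be harmless, since all are removed in the next step.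

Step 11
Reactants: 24 (2S)-8-{[3-acetyl-2,4,6-tris(methoxymethoxy)-5-methylphenyl]methyl}-5-ethoxy-7-(methoxymethoxy)-6-(3-methylbut-2-enyl)-2-phenyl-2,3-dihydro-4H-chromen-4-one
Product: 25 (2S)-8-[(3-acetyl-2,4,6-trihydroxy-5-methylphenyl)methyl]-5-ethoxy-7-hydroxy-6-(3-methylbut-2-enyl)-2-phenyl-2,3-dihydro-4H-chromen-4-one
Conditions: HCl (3 M aq.), MeOH/THF, rt
Reagents that add atoms: none
Why: Acid-catalysed acetal exchange with methanol removes the four methoxymethyl groups; at room temperature the prenyl group, the flavanone and the ethyl ether should be unaffected.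

Step 12
Reactants: 25 (2S)-8-[(3-acetyl-2,4,6-trihydroxy-5-methylphenyl)methyl]-5-ethoxy-7-hydroxy-6-(3-methylbut-2-enyl)-2-phenyl-2,3-dihydro-4H-chromen-4-one
Product: 26 (2S)-8-[(3-acetyl-2,4,6-trihydroxy-5-methylphenyl)methyl]-5,7-dihydroxy-6-(3-methylbut-2-enyl)-2-phenyl-2,3-dihydro-4H-chromen-4-one
Conditions: MgI2·OEt2 (6 equiv), THF, 55 °C; then cold 1 M HCl
Reagents that add atoms: none
Why: Chelation-directed dealkylation: magnesium bridges the C4 carbonyl and O5, and iodide removes the ethyl group by SN2, so only the peri ether is cleaved. No protic acid is present, so the prenyl group between two phenols should survive, and the medium is not basic, so C2 should not epimerise through ring opening.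

## Compound list

1 | 5-methylhex-4-enoic acid | CC(C)=CCCC(=O)O | starting material
2 | 5-methylhex-4-enoyl chloride | CC(C)=CCCC(=O)Cl | intermediate
3 | ethoxyacetylene | CCOC#C | starting material
4 | (3-methylbut-2-enyl)ketene (5-methylhexa-1,4-dien-1-one) | CC(C)=CCC=C=O | intermediate (not isolated)
5 | rac-3-ethoxy-4-(3-methylbut-2-enyl)cyclobut-2-en-1-one | CCOC1=CC(=O)C1CC=C(C)C | intermediate
6 | 3-methoxyprop-1-yne | COCC#C | starting material
7 | lithium 3-methoxyprop-1-yn-1-ide | COCC#[C-].[Li+] | intermediate (not isolated)
8 | lithium 3-methoxyprop-1-yn-1-olate | COCC#C[O-].[Li+] | intermediate (not isolated)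
9 | 3-methoxy-1-(triisopropylsilyloxy)prop-1-yne | COCC#CO[Si](C(C)C)(C(C)C)C(C)C | intermediate
10 | (3Z)-3-ethoxy-7-methylocta-1,3,6-trien-1-one | O=C=C/C(OCC)=C/CC=C(C)C | intermediate (not isolated)
11 | rac-4-[(1Z)-1-ethoxy-5-methylhexa-1,4-dienyl]-2-(methoxymethyl)-3-(triisopropylsilyloxy)cyclobut-2-en-1-one | COCC1=C(O[Si](C(C)C)(C(C)C)C(C)C)C(/C(OCC)=C/CC=C(C)C)C1=O | intermediate (not isolated)
12 | (3E,5Z)-5-ethoxy-2-(methoxymethyl)-9-methyl-3-(triisopropylsilyloxy)deca-1,3,5,8-tetraen-1-one | O=C=C(COC)/C(O[Si](C(C)C)(C(C)C)C(C)C)=C\C(OCC)=C\CC=C(C)C | intermediate (not isolated)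
13 | rac-5-ethoxy-2-(methoxymethyl)-6-(3-methylbut-2-enyl)-3-(triisopropylsilyloxy)cyclohexa-2,4-dien-1-one | COCC1=C(O[Si](C(C)C)(C(C)C)C(C)C)C=C(OCC)C(CC=C(C)C)C1=O | intermediate (not isolated)
14 | 3-ethoxy-6-(methoxymethyl)-2-(3-methylbut-2-enyl)-5-(triisopropylsilyloxy)phenol | COCc1c(O)c(CC=C(C)C)c(OCC)cc1O[Si](C(C)C)(C(C)C)C(C)C | intermediate
15 | 1-(2,4,6-trihydroxy-3-methylphenyl)ethanone | CC(=O)c1c(O)cc(O)c(C)c1O | starting material
16 | 3-ethoxy-6-methylidene-2-(3-methylbut-2-enyl)-5-(triisopropylsilyloxy)cyclohexa-2,4-dien-1-one | C=C1C(=O)C(CC=C(C)C)=C(OCC)C=C1O[Si](C(C)C)(C(C)C)C(C)C | intermediate (not isolated)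
17 | 1-[3-({4-ethoxy-2-hydroxy-3-(3-methylbut-2-enyl)-6-(triisopropylsilyloxy)phenyl}methyl)-2,4,6-trihydroxy-5-methylphenyl]ethanone | CC(=O)c1c(O)c(C)c(O)c(Cc2c(O)c(CC=C(C)C)c(OCC)cc2O[Si](C(C)C)(C(C)C)C(C)C)c1O | intermediate
18 | 1-[3-({4-ethoxy-2-(methoxymethoxy)-3-(3-methylbut-2-enyl)-6-(triisopropylsilyloxy)phenyl}methyl)-2,4,6-tris(methoxymethoxy)-5-methylphenyl]ethanone | CC(=O)c1c(OCOC)c(C)c(OCOC)c(Cc2c(OCOC)c(CC=C(C)C)c(OCC)cc2O[Si](C(C)C)(C(C)C)C(C)C)c1OCOC | intermediate
19 | 1-[3-({4-ethoxy-6-hydroxy-2-(methoxymethoxy)-3-(3-methylbut-2-enyl)phenyl}methyl)-2,4,6-tris(methoxymethoxy)-5-methylphenyl]ethanone | CC(=O)c1c(OCOC)c(C)c(OCOC)c(Cc2c(OCOC)c(CC=C(C)C)c(OCC)cc2O)c1OCOC | intermediate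
20 | ethyl (3R)-3-hydroxy-3-phenylpropanoate | CCOC(=O)C[C@@H](O)c1ccccc1 | starting material
21 | ethyl (3S)-3-{2-[(3-acetyl-2,4,6-tris(methoxymethoxy)-5-methylphenyl)methyl]-5-ethoxy-3-(methoxymethoxy)-4-(3-methylbut-2-enyl)phenoxy}-3-phenylpropanoate | CCOC(=O)C[C@H](Oc1cc(OCC)c(CC=C(C)C)c(OCOC)c1Cc1c(OCOC)c(C)c(OCOC)c(C(C)=O)c1OCOC)c1ccccc1 | intermediate
22 | (3S)-3-{2-[(3-acetyl-2,4,6-tris(methoxymethoxy)-5-methylphenyl)methyl]-5-ethoxy-3-(methoxymethoxy)-4-(3-methylbut-2-enyl)phenoxy}-3-phenylpropanoic acid | OC(=O)C[C@H](Oc1cc(OCC)c(CC=C(C)C)c(OCOC)c1Cc1c(OCOC)c(C)c(OCOC)c(C(C)=O)c1OCOC)c1ccccc1 | intermediate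
23 | mixed anhydride of 22 with trifluoroacetic acid | FC(F)(F)C(=O)OC(=O)C[C@H](Oc1cc(OCC)c(CC=C(C)C)c(OCOC)c1Cc1c(OCOC)c(C)c(OCOC)c(C(C)=O)c1OCOC)c1ccccc1 | intermediate (not isolated)
24 | (2S)-8-{[3-acetyl-2,4,6-tris(methoxymethoxy)-5-methylphenyl]methyl}-5-ethoxy-7-(methoxymethoxy)-6-(3-methylbut-2-enyl)-2-phenyl-2,3-dihydro-4H-chromen-4-one | CC(=O)c1c(OCOC)c(C)c(OCOC)c(Cc2c(OCOC)c(CC=C(C)C)c(OCC)c3c2O[C@H](c2ccccc2)CC3=O)c1OCOC | intermediate
25 | (2S)-8-[(3-acetyl-2,4,6-trihydroxy-5-methylphenyl)methyl]-5-ethoxy-7-hydroxy-6-(3-methylbut-2-enyl)-2-phenyl-2,3-dihydro-4H-chromen-4-one | CC(=O)c1c(O)c(C)c(O)c(Cc2c(O)c(CC=C(C)C)c(OCC)c3c2O[C@H](c2ccccc2)CC3=O)c1O | intermediate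
26 | (2S)-8-[(3-acetyl-2,4,6-trihydroxy-5-methylphenyl)methyl]-5,7-dihydroxy-6-(3-methylbut-2-enyl)-2-phenyl-2,3-dihydro-4H-chromen-4-one | CC(=O)c1c(O)c(C)c(O)c(Cc2c(O)c(CC=C(C)C)c(O)c3c2O[C@H](c2ccccc2)CC3=O)c1O | target

## Step count and least certain steps

Total: 12 steps. Longest linear sequence: 11 steps (steps 1, 2 and 4 to 12, from 1 to 26); step 3 is a one-step branch that joins at step 4.

**Step 4 (key step).** The ethoxy group makes 5 a vinylogous ester, and this stabilisation is likely to slow the 4π ring opening. The temperature then needed may reach the range where 9 isomerises by a 1,3-silyl shift, where 14 begins to lose its methoxy group, or where 10 is consumed by dimerisation. Fallback: the ring opening is driven by light instead of heat. 5 and 9 are irradiated (about 300 nm) in a non-polar solvent at room temperature, so that 10 forms without heating and is captured as 11; brief warming then takes 11 through 12 and 13 to 14. The fallback sets out from 5 and 9 and returns at 14; it makes no new compound.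

**Step 5.** The most likely failure is competition for the quinone methide: attack by C4a or by the phenol of a second molecule of 14 leads to oligomers, and the acid may also close the prenyl group onto the C7–OH. Fallback: the leaving group is moved from oxygen to nitrogen, so that the quinone methide is released by base and ring D reacts as its more nucleophilic phenolate. The commercial dimethylamino analogue of 6 (N,N-dimethylprop-2-yn-1-amine) is converted as in step 3 into N,N-dimethyl-3-(triisopropylsilyloxy)prop-2-yn-1-amine F1. Benzannulation of F1 with 5 as in step 4 gives 2-[(dimethylamino)methyl]-5-ethoxy-6-(3-methylbut-2-enyl)-3-(triisopropylsilyloxy)phenol F2. Methyl iodide converts F2 into the trimethylammonium iodide F3. F3 with 15 and Et3N in MeCN at room temperature releases 16, which the phenolate of 15 captures to give 17. The fallback sets out from 5 and returns at 17.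

**Step 12.** Iodide attack on an ethyl group is slower than on a methyl group, so conversion may stall; forcing the reaction risks erosion of the C2 configuration through Lewis-acid-assisted opening of ring C. Fallback: the order of deprotection is changed. 24, still fully protected, is treated with BCl3 in CH2Cl2 from −78 °C upwards and quenched cold. The boron halide cleaves the four acetal ethers and, through the O5/C4 chelate, the ethyl ether in one operation, and because no free phenol is present no hydrogen chloride forms while the prenyl group is exposed. The fallback sets out from 24 and returns at 26, bypassing 25; it makes no new compound.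

**Step 8.** The activated hydroxy ester may be diverted by β-elimination to the cinnamate (its α-hydrogens are acidic), substitution at the hindered phenol may be slow, and partial ionisation of the benzylic centre would lower the enantiomeric purity. Fallback: a partner without acidic α-hydrogens is used and the acid is made by oxidation. Mitsunobu reaction of 19 with (R)-3-chloro-1-phenylpropan-1-ol gives, with inversion, the (S)-3-chloro-1-phenylpropyl ether F4. CsOAc in DMF displaces chloride to give the acetate F5, and K2CO3 in MeOH frees the primary alcohol F6. TEMPO with PhI(OAc)2 in aqueous MeCN oxidises F6 to acid 22. The fallback sets out from 19 and returns at 22.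

**Step 10.** The acid released may ionise the benzylic C2–O bond (elimination to a cinnamic acid and 19, or racemisation), or strip acetal ethers and then close the prenyl group onto a freed phenol. Fallback: the acylating species is changed to a discrete acyl chloride made and used without protic acid. 22 is converted with 1-chloro-N,N,2-trimethylprop-1-en-1-amine into the acid chloride F7. F7 is closed at −78 °C with AgOSO2CF3 in the presence of 2,6-di-tert-butyl-4-methylpyridine, which takes up the proton released, to give 24. The fallback sets out from 22 and returns at 24.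

## Further compounds

F0 | step 4 | none | none
F1 | step 5 | N,N-dimethyl-3-(triisopropylsilyloxy)prop-2-yn-1-amine | CN(C)CC#CO[Si](C(C)C)(C(C)C)C(C)C
F2 | step 5 | 2-[(dimethylamino)methyl]-5-ethoxy-6-(3-methylbut-2-enyl)-3-(triisopropylsilyloxy)phenol | CN(C)Cc1c(O)c(CC=C(C)C)c(OCC)cc1O[Si](C(C)C)(C(C)C)C(C)C
F3 | step 5 | {[4-ethoxy-2-hydroxy-3-(3-methylbut-2-enyl)-6-(triisopropylsilyloxy)phenyl]methyl}trimethylammonium iodide | C[N+](C)(C)Cc1c(O)c(CC=C(C)C)c(OCC)cc1O[Si](C(C)C)(C(C)C)C(C)C.[I-]
F0 | step 12 | none | none
F4 | step 8 | 1-[3-({6-[(1S)-3-chloro-1-phenylpropoxy]-4-ethoxy-2-(methoxymethoxy)-3-(3-methylbut-2-enyl)phenyl}methyl)-2,4,6-tris(methoxymethoxy)-5-methylphenyl]ethanone | ClCC[C@H](Oc1cc(OCC)c(CC=C(C)C)c(OCOC)c1Cc1c(OCOC)c(C)c(OCOC)c(C(C)=O)c1OCOC)c1ccccc1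
F5 | step 8 | (3S)-3-{2-[(3-acetyl-2,4,6-tris(methoxymethoxy)-5-methylphenyl)methyl]-5-ethoxy-3-(methoxymethoxy)-4-(3-methylbut-2-enyl)phenoxy}-3-phenylpropyl acetate | CC(=O)OCC[C@H](Oc1cc(OCC)c(CC=C(C)C)c(OCOC)c1Cc1c(OCOC)c(C)c(OCOC)c(C(C)=O)c1OCOC)c1ccccc1
F6 | step 8 | (3S)-3-{2-[(3-acetyl-2,4,6-tris(methoxymethoxy)-5-methylphenyl)methyl]-5-ethoxy-3-(methoxymethoxy)-4-(3-methylbut-2-enyl)phenoxy}-3-phenylpropan-1-ol | OCC[C@H](Oc1cc(OCC)c(CC=C(C)C)c(OCOC)c1Cc1c(OCOC)c(C)c(OCOC)c(C(C)=O)c1OCOC)c1ccccc1
F7 | step 10 | (3S)-3-{2-[(3-acetyl-2,4,6-tris(methoxymethoxy)-5-methylphenyl)methyl]-5-ethoxy-3-(methoxymethoxy)-4-(3-methylbut-2-enyl)phenoxy}-3-phenylpropanoyl chloride | ClC(=O)C[C@H](Oc1cc(OCC)c(CC=C(C)C)c(OCOC)c1Cc1c(OCOC)c(C)c(OCOC)c(C(C)=O)c1OCOC)c1ccccc1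
A1 | alternative 1 | (3R)-3-(tert-butyldiphenylsilyloxy)-1-[2-hydroxy-4,6-bis(methoxymethoxy)-5-(3-methylbut-2-enyl)phenyl]-3-phenylpropan-1-one | CC(C)=CCc1c(OCOC)cc(O)c(C(=O)C[C@@H](O[Si](c2ccccc2)(c2ccccc2)C(C)(C)C)c2ccccc2)c1OCOC
A2 | alternative 1 | 3,5-bis(methoxymethoxy)-4-(3-methylbut-2-enyl)-2-(trimethylsilyl)phenyl trifluoromethanesulfonate | COCOc1cc(OS(=O)(=O)C(F)(F)F)c([Si](C)(C)C)c(OCOC)c1CC=C(C)C
A3 | alternative 1 | (3R)-3-(tert-butyldiphenylsilyloxy)-3-phenylpropanoic acid | OC(=O)C[C@@H](O[Si](c1ccccc1)(c1ccccc1)C(C)(C)C)c1ccccc1
A4 | alternative 2 | (2S)-8-[(3-acetyl-2,4,6-trihydroxy-5-methylphenyl)methyl]-5,7-bis(methoxymethoxy)-6-(3-methylbut-2-enyl)-2-phenyl-2,3-dihydro-4H-chromen-4-one | CC(=O)c1c(O)c(C)c(O)c(Cc2c(OCOC)c(CC=C(C)C)c(OCOC)c3c2O[C@H](c2ccccc2)CC3=O)c1O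
A5 | alternative 2 | ethyl (3S)-3-[3,5-bis(methoxymethoxy)-4-(3-methylbut-2-enyl)phenoxy]-3-phenylpropanoate | CCOC(=O)C[C@H](Oc1cc(OCOC)c(CC=C(C)C)c(OCOC)c1)c1ccccc1
A6 | alternative 2 | (3S)-3-{2-[(3-acetyl-2,4,6-trihydroxy-5-methylphenyl)methyl]-3,5-bis(methoxymethoxy)-4-(3-methylbut-2-enyl)phenoxy}-3-phenylpropanoic acid | CC(=O)c1c(O)c(C)c(O)c(Cc2c(OCOC)c(CC=C(C)C)c(OCOC)cc2O[C@H](c2ccccc2)CC(=O)O)c1O
A7 | alternative 3 | (2S)-5,7-bis(tert-butyldimethylsilyloxy)-6-(3-methylbut-2-enyl)-2-phenyl-2,3-dihydro-4H-chromen-4-one | CC(C)=CCc1c(O[Si](C)(C)C(C)(C)C)cc2c(c1O[Si](C)(C)C(C)(C)C)C(=O)C[C@@H](c1ccccc1)O2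
A8 | alternative 3 | 1-[2-(benzyloxy)-4,6-bis(tert-butyldimethylsilyloxy)-5-(3-methylbut-2-enyl)phenyl]-2-diazoethan-1-one | CC(C)=CCc1c(O[Si](C)(C)C(C)(C)C)cc(OCc2ccccc2)c(C(=O)C=[N+]=[N-])c1O[Si](C)(C)C(C)(C)C
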